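## Analysis of the target

Target 15 is a flavonol. It is a 4H-chromen-4-one (ring A fused to the pyranone ring C) with a 3,4,5-trimethoxyphenyl ring B at C2, hydroxyls at C3 and C5, and methoxyls at C7 and C8. It has no stereocentre, so the task is purely one of substitution pattern and of telling oxygen atoms apart. Ring A is pentasubstituted: C5, C7, C8 and C8a all carry oxygen and only C6 carries hydrogen. The two carbons that flank C4a, namely C5 and C8a, both bear oxygen. Whichever of them closes ring C decides between the 5,7,8-pattern wanted here and the isomeric 5,6,7-pattern, which is why routes through a 2,6-dihydroxyaryl ketone are ambiguous. Sensitive features are the 3-hydroxy-4-keto enol (oxidized easily under base), the chelated C5 hydroxyl next to an 8-alkoxy chromone (Wessely–Moser isomerization under strong acid), and five methyl ethers that must stay while one phenol stays free. The strategy reads C5(OH)–C6(H)–C7(OMe)–C8(OMe) as the four carbons of a 1,3,4-trioxygenated ketene acetal diene. C4a and C8a then come from an alkyne that carries the acyl carbon C4 on one end and a bromine on the other, and the bromine marks the single carbon to which O1 will be attached.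

## Retrosynthetic reasoning

**C3–O bond and the C5 mask (15 to 12).** Target 15 is traced back to flavone 12, which lacks the C3 hydroxyl and has its C5 oxygen masked as a methoxymethyl ether. The C3–O bond is cut last because an α-hydroxy-1,3-diketone carried through ring closure would be exposed to acyl migration and oxidation under basic, copper-containing conditions. Forward, the C2=C3 bond of 12 is epoxidized with a dioxirane (13), acid opens the epoxide to the enol (14), and the same acid frees the C5 hydroxyl.

**O1–C8a bond (12 to 11).** Flavone 12 is opened at O1–C8a to the 1,3-diketone 11, whose ring A carries bromine at the future C8a. This cut is chosen over the usual closure of a phenol onto a carbonyl because it removes the C5/C8a ambiguity. Only the brominated carbon can accept the enol oxygen, and the C5 oxygen is masked. Forward, a copper-catalysed intramolecular O-arylation has to join the enol oxygen of the aroyl-side carbonyl to the aryl bromide.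

**C2–C3 bond (11 to 9 and 10).** Diketone 11 is cut between C2 and C3 into the methyl ketone 9 and the acid chloride 10. This is a Claisen-type C-acylation of a ketone enolate and brings in ring B and C2 in one operation from a commercial acid chloride. An ester rearrangement through the phenol is not used, because it would free the C5 hydroxyl just before ring closure.

**Protecting group (9 to 8).** Ketone 9 is the methoxymethyl ether of phenol 8. The mask is needed because the free C5 phenol, ortho to the acyl group, could itself close the pyranone onto the diketone. That would place bromine at C5 and the methoxyls at C6 and C7. An acetal is chosen because it survives base, enolates and copper, and leaves under the acid already needed for the epoxide opening.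

**C4a–C5 and C8–C8a bonds (8 to 3 and 5).** Ring A of 8 is cut into diene 3 and bromoalkynone 5. Cutting here builds the whole oxygen pattern from acyclic pieces and avoids substituting a preformed arene, where the C6 position would react first. The diene supplies C5 to C8 with their oxygens, and the alkyne supplies C4a with the acetyl group and C8a with bromine. Forward, the cycloaddition has to be regioselective and the adduct has to aromatize with the C8 methoxyl retained and the C5 oxygen set free.

**The two partners (3 to 2 to 1; 5 to 4).** Diene 3 is the silyl dienolate of the β-methoxy enoate 2, which is the methyl enol ether of the commercial keto ester 1. Bromoalkynone 5 is the product of silver-catalysed bromination of the commercial terminal ynone 4. Both cuts are functional-group changes only, so the key step is reached in three short operations.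

## Alternatives that were turned down

**Alternative 1:** Ring C is cut at C3–C4 and C2=C3, so that a one-carbon ylide joins an acid chloride and a neighbouring aryl ester.
- Forward step: the α-benzyloxy ylide A3 is C-acylated by the O-aroylsalicyloyl chloride A2, and the resulting keto ylide undergoes an intramolecular Wittig reaction with the aryl ester carbonyl to give the 3-benzyloxyflavone A1.
- For it: it is convergent, the C3 oxygen arrives already protected, and neither a C–O coupling nor a late C3 oxidation is needed. On those two points it is stronger than the chosen route.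
- Against it: A2 presupposes a fully substituted ring-A salicylic acid, so the real difficulty is only moved upstream into classical arene substitution. A1 also carries C5 as a methyl ether, so the end requires a chelation-controlled cleavage of one methyl ether out of six. The non-stabilized alkoxy ylide must be used in excess and could also attack the activated aryl ester.
- Comparison: the chosen strategy builds ring A from acyclic pieces with C5 never methylated, which Alternative 1 cannot offer.

**Alternative 2:** Ring C is cut at C4–C4a and O1–C2, joining a phenol and a cinnamaldehyde.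
- Forward step: a boronic-acid-templated condensation of phenol A5 with aldehyde A6 forms C4–C4a, and the derived ortho-quinone methide closes by oxa-6π electrocyclization to the 2H-chromene A4.
- For it: the skeleton is assembled in one step from simple partners, with ortho-selectivity enforced by the template. In step economy up to the skeleton it is stronger than the chosen route.
- Against it: A4 is at the wrong oxidation level. C4 must become a ketone, C3 must be hydroxylated and C2–C3 must be unsaturated. That is at least three redox operations on an electron-rich 2H-chromene that reopens easily to the quinone methide. C5 is again a methyl ether that must be cleaved selectively at the end.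
- Comparison: the chosen strategy delivers the C4 carbonyl and the free C5 hydroxyl directly from the key step and needs only one late oxidation.

**Alternative 3:** Ring A is cut at C4a–C5, C5–C6 and C8–C8a.
- Forward step: the cyclobutenone A8 opens thermally to a 1,2-dimethoxyvinylketene, which adds to the siloxyalkyne A9. After 4π opening and 6π closure this gives the phenol A7.
- For it: A7 carries all four ring-A oxygens, with O1 already present as a silyl ether, C5 as a free phenol and the acyl group as a ketal. The regiochemistry is fixed by the mechanism and no aryl C–O coupling is needed. On these points it is stronger than the chosen route.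
- Against it: both partners need several steps each (a dioxygenated cyclobutenone, and a siloxyalkyne from an ester homologation). The benzannulation needs prolonged heating of acid-sensitive material, and the endgame still has to switch protecting groups before ring C can be built.
- Comparison: the chosen strategy reaches its key step in three operations from commercial four-carbon compounds and runs it at or below room temperature. The price is one copper-catalysed ring closure.

Key step: step 4

Remark on the chemistry: diene 3 is assumed to form with the C4 methoxyl trans to C2; the geometry at C1 has no bearing on the product. Bromoalkynone 5 is volatile and lachrymatory and is assumed to be used as a freshly prepared solution.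

## Route

**Step 1**
Reactants: 1 methyl 4-methoxy-3-oxobutanoate (methyl 4-methoxyacetoacetate)
Product: 2 methyl (E)-3,4-dimethoxybut-2-enoate
Conditions: HC(OMe)3, H2SO4 (cat.), MeOH, rt; then TsOH (cat.), 120 °C, distil
Reagents that add atoms: trimethyl orthoformate, COC(OC)OC
Why: Acid-catalysed ketalization of the ketone followed by loss of methanol towards the ester gives the conjugated β-methoxy enoate (enol ether formation); the E isomer, with the CH2OMe group cis to the ester, is the thermodynamic one.

**Step 2**
Reactants: 2 methyl (E)-3,4-dimethoxybut-2-enoate
Product: 3 (1Z,3Z)-1,3,4-trimethoxy-1-(trimethylsilyloxy)buta-1,3-diene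
Conditions: LiN(i-Pr)2, THF, −78 °C; Me3SiCl, −78 °C → rt; pentane, filter under Ar; used crude
Reagents that add atoms: chlorotrimethylsilane, C[Si](C)(C)Cl
Why: Kinetic γ-deprotonation of the enoate (the CH2OMe group lies cis to the coordinating ester carbonyl) gives the extended dienolate, which is O-silylated; this is the standard preparation of vinylogous silyl ketene acetal dienes from β-alkoxy enoates.

**Step 3**
Reactants: 4 but-3-yn-2-one
Product: 5 4-bromobut-3-yn-2-one
Conditions: NBS, AgNO3 (10 mol %), acetone, rt, dark; pentane, filter; handled as a PhMe solution
Reagents that add atoms: N-bromosuccinimide, O=C1CCC(=O)N1Br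
Why: Silver-catalysed electrophilic bromination of a terminal alkyne through the silver acetylide; the method is routine for propiolates and ynones and leaves the ketone untouched.

**Step 4**
Reactants: 3 (1Z,3Z)-1,3,4-trimethoxy-1-(trimethylsilyloxy)buta-1,3-diene; 5 4-bromobut-3-yn-2-one
Product: 8 1-(2-bromo-6-hydroxy-3,4-dimethoxyphenyl)ethanone, via silyl ketal cycloadduct 6 (not isolated), via cross-conjugated dienone 7 (not isolated)
Conditions: PhMe, −40 °C → rt; then 1 M HCl, THF, 0 °C
Reagents that add atoms: none
Why: The closest known reaction type is the Diels–Alder benzannulation of 1-alkoxy-1-silyloxy-3-alkoxybutadienes with acetylenic ketones and esters, applied here to a 4-methoxylated diene and a β-bromo ynone, a pairing that is new but stays within that class. The cycloaddition is expected to be a strongly asynchronous [4+2] process: the donor oxygens at C1 and C3 of 3 place the largest HOMO coefficient on C4, which bonds first to the bromine-bearing β-carbon of 5 (largest LUMO coefficient), and the incipient allenolate carbon then closes onto the acetal carbon. Ring A is thus formed by an intermolecular cycloaddition that makes C8–C8a and C4a–C5 and gives the 1,4-cyclohexadiene 6. Regiochemistry is the only selectivity the step needs, and this donor–acceptor match fixes it, placing the acetyl group next to the ketal carbon and the bromine next to the methoxylated sp3 carbon. Because the future C8 carries a hydrogen and the future C5 is a methyl silyl ketal, aromatization can only proceed by collapse of the ketal: dilute acid cleaves the O–Si bond, methanol is expelled to give dienone 7, and 7 enolizes at once to the phenol. The C5 oxygen therefore emerges free and already distinguished from the C7 and C8 methoxyls, while the vinylic bromine is not a leaving group in this sequence and stays at the future C8a. Two stereocentres arise transiently in 6 and both are erased on aromatization, so no stereocontrol is required. The outward C4 methoxyl of 3 keeps the s-cis conformer accessible, and the low temperature is meant to keep the diene from attacking or displacing bromine.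

**Step 5**
Reactants: 8 1-(2-bromo-6-hydroxy-3,4-dimethoxyphenyl)ethanone
Product: 9 1-[2-bromo-3,4-dimethoxy-6-(methoxymethoxy)phenyl]ethanone
Conditions: NaH (1.1 equiv), DMF, 0 °C; MOMCl, 0 °C → rt
Reagents that add atoms: chloromethyl methyl ether, COCCl
Why: Williamson-type O-alkylation of the sodium phenoxide; the phenol is far more acidic than the methyl ketone, so one equivalent of NaH deprotonates it selectively, and the acetal then blocks the C5 oxygen from closing ring C on the wrong side.

**Step 6**
Reactants: 9 1-[2-bromo-3,4-dimethoxy-6-(methoxymethoxy)phenyl]ethanone; 10 3,4,5-trimethoxybenzoyl chloride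
Product: 11 1-[2-bromo-3,4-dimethoxy-6-(methoxymethoxy)phenyl]-3-(3,4,5-trimethoxyphenyl)propane-1,3-dione
Conditions: LiN(SiMe3)2 (2.2 equiv), THF, −78 °C; then 10, −78 → 0 °C; aq. NH4Cl
Reagents that add atoms: none
Why: Crossed Claisen condensation (C-acylation of the kinetic lithium enolate by the aroyl chloride) forms C2–C3; the second equivalent of base converts the more acidic diketone into its enolate, which stops double acylation, and the amide base does not touch the aryl bromide.

**Step 7**
Reactants: 11 1-[2-bromo-3,4-dimethoxy-6-(methoxymethoxy)phenyl]-3-(3,4,5-trimethoxyphenyl)propane-1,3-dione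
Product: 12 7,8-dimethoxy-5-(methoxymethoxy)-2-(3,4,5-trimethoxyphenyl)-4H-chromen-4-one
Conditions: CuI (10 mol %), 1,10-phenanthroline (20 mol %), K2CO3 (2 equiv), DMF, 100 °C, N2
Reagents that add atoms: none
Why: Intramolecular Ullmann-type O-arylation of a 1-(2-bromoaryl)-1,3-diketone, a known route to chromones: the diketonate binds monovalent copper, the ortho-acyl group activates the C–Br bond, and only the enol oxygen of the aroyl-side carbonyl can reach C8a through a six-membered ring, so O1–C8a forms and the pyranone results directly.

**Step 8**
Reactants: 12 7,8-dimethoxy-5-(methoxymethoxy)-2-(3,4,5-trimethoxyphenyl)-4H-chromen-4-one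
Product: 15 3,5-dihydroxy-7,8-dimethoxy-2-(3,4,5-trimethoxyphenyl)-4H-chromen-4-one (the target), via flavone 2,3-epoxide 13 (not isolated), via MOM-protected flavonol 14 (not isolated)
Conditions: DMDO (acetone solution), CH2Cl2, 0 °C → rt; evaporate; then 2 M HCl, MeOH–THF, 40 °C
Reagents that add atoms: dimethyldioxirane, CC1(C)OO1
Why: Dioxirane epoxidation of the C2=C3 enol ether bond of a 5-alkoxyflavone followed by acid-induced opening at C2 (benzylic and stabilized by O1) and loss of H3 is a known flavone-to-flavonol conversion; the same mild acid cleaves the methoxymethyl acetal, helped by the peri carbonyl, and is kept well below the severity at which a Wessely–Moser isomerization would set in.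

## Compound list

1 | methyl 4-methoxy-3-oxobutanoate | COCC(=O)CC(=O)OC | starting material
2 | methyl (E)-3,4-dimethoxybut-2-enoate | COC/C(OC)=C\C(=O)OC | intermediate
3 | (1Z,3Z)-1,3,4-trimethoxy-1-(trimethylsilyloxy)buta-1,3-diene | CO/C=C(OC)/C=C(/OC)O[Si](C)(C)C | intermediate
4 | but-3-yn-2-one | CC(=O)C#C | starting material
5 | 4-bromobut-3-yn-2-one | CC(=O)C#CBr | intermediate
6 | 1-[2-bromo-3,4,6-trimethoxy-6-(trimethylsilyloxy)cyclohexa-1,4-dien-1-yl]ethanone (not isolated; mixture of diastereomers, both stereocentres lost on aromatization) | CC(=O)C1=C(Br)C(OC)C(OC)=CC1(OC)O[Si](C)(C)C | intermediate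
7 | 2-acetyl-3-bromo-4,5-dimethoxycyclohexa-2,5-dien-1-one (not isolated; racemic, one enantiomer drawn) | CC(=O)C1=C(Br)[C@@H](OC)C(OC)=CC1=O | intermediate
8 | 1-(2-bromo-6-hydroxy-3,4-dimethoxyphenyl)ethanone | CC(=O)c1c(O)cc(OC)c(OC)c1Br | intermediate
9 | 1-[2-bromo-3,4-dimethoxy-6-(methoxymethoxy)phenyl]ethanone | CC(=O)c1c(OCOC)cc(OC)c(OC)c1Br | intermediate
10 | 3,4,5-trimethoxybenzoyl chloride | COc1cc(C(Cl)=O)cc(OC)c1OC | starting material
11 | 1-[2-bromo-3,4-dimethoxy-6-(methoxymethoxy)phenyl]-3-(3,4,5-trimethoxyphenyl)propane-1,3-dione (drawn as the diketo tautomer) | COCOc1cc(OC)c(OC)c(Br)c1C(=O)CC(=O)c1cc(OC)c(OC)c(OC)c1 | intermediate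
12 | 7,8-dimethoxy-5-(methoxymethoxy)-2-(3,4,5-trimethoxyphenyl)-4H-chromen-4-one | COCOc1cc(OC)c(OC)c2oc(-c3cc(OC)c(OC)c(OC)c3)cc(=O)c12 | intermediate
13 | 2,3-epoxy-7,8-dimethoxy-5-(methoxymethoxy)-2-(3,4,5-trimethoxyphenyl)chroman-4-one (not isolated; racemic, one enantiomer drawn, cis-fused) | COCOc1cc(OC)c(OC)c2O[C@@]3(c4cc(OC)c(OC)c(OC)c4)O[C@H]3C(=O)c12 | intermediate
14 | 3-hydroxy-7,8-dimethoxy-5-(methoxymethoxy)-2-(3,4,5-trimethoxyphenyl)-4H-chromen-4-one (not isolated) | COCOc1cc(OC)c(OC)c2oc(-c3cc(OC)c(OC)c(OC)c3)c(O)c(=O)c12 | intermediate
15 | 3,5-dihydroxy-7,8-dimethoxy-2-(3,4,5-trimethoxyphenyl)-4H-chromen-4-one | COc1cc(-c2oc3c(OC)c(OC)cc(O)c3c(=O)c2O)cc(OC)c1OC | target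

## Step count and least certain steps

Total step count: 8. Longest linear sequence: 7 steps (steps 1, 2, 4, 5, 6, 7, 8); step 3 is a one-step branch.

**Step 4 (key step).**
- Risk: the ketene acetal attacks at bromine or displaces bromide by addition–elimination instead of closing the ring, so that diene is consumed without forming ring A. A lesser risk is aromatization by loss of silanol instead of methanol, which would leave the C5 oxygen methylated; a chelation-controlled cleavage with BCl3 ortho to the acetyl group would correct that.
- Fallback (from 3 and 4, back at 8): the bromine is taken off the dienophile and introduced afterwards by umpolung of the ring.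
  - Diene 3 and but-3-yn-2-one 4 should undergo the same cycloaddition–aromatization (PhMe, 0 °C → rt; 1 M HCl) to give 1-(2-hydroxy-4,5-dimethoxyphenyl)ethanone F1, a para-methoxyphenol.
  - Oxidative dearomatization with PhI(OAc)2 in MeOH at 0 °C should give the quinone monoketal 2-acetyl-4,4,5-trimethoxycyclohexa-2,5-dien-1-one F2. In F2 the former C8a is the β-carbon of an alkylidene 1,3-dicarbonyl unit.
  - Conjugate addition of bromide at that carbon (anhydrous HBr in AcOH–CH2Cl2, −20 °C), followed by loss of methanol from the ketal carbon, rearomatizes the ring and should give 8.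
  - Direct electrophilic bromination of F1 is not an option, because it would go ortho to the phenol at the future C6.

**Step 2.**
- Risk: γ-deprotonation competes with attack of the amide base on the ester, or it delivers the C3=C4 bond with the methoxyl turned inward, which would make the s-cis conformer hard to reach. The diene may also hydrolyse on handling.
- Fallback (from 1, back at 8): the γ-carbon is activated through a silyl enol ether and the C7 methyl group is put on after the ring is made.
  - Me3SiCl/Et3N (PhMe, rt) should convert 1 into methyl 4-methoxy-3-(trimethylsilyloxy)but-2-enoate F3.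
  - LiN(i-Pr)2/Me3SiCl (THF, −78 °C) should then give 1,4-dimethoxy-1,3-bis(trimethylsilyloxy)buta-1,3-diene F4, a member of the established class of 1,3-bis(silyloxy) dienes of β-keto esters.
  - Cycloaddition of F4 with 5 and acidic work-up should give 1-(2-bromo-4,6-dihydroxy-3-methoxyphenyl)ethanone F5.
  - Methylation of the hydroxyl para to the acetyl group (Me2SO4, 1 equiv, K2CO3, acetone) returns to 8. That hydroxyl is not hydrogen-bonded to the carbonyl and is the more acidic one.

**Step 7.**
- Risk: slow activation of a C–Br bond flanked by two ortho substituents on an electron-rich ring, with hydrodebromination or retro-Claisen cleavage of the diketone taking over at the temperature needed.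
- Fallback (from 9, back at 12): O1 is attached before ring C is built, and the ring is then closed through the new phenol.
  - Hydroxylation of the bromide with a zerovalent palladium catalyst (Pd2(dba)3, t-BuXPhos, KOH, dioxane–H2O, 100 °C) should give 1-[2-hydroxy-3,4-dimethoxy-6-(methoxymethoxy)phenyl]ethanone F6.
  - Claisen–Schmidt condensation with 3,4,5-trimethoxybenzaldehyde (KOH, EtOH, rt) should give (E)-1-[2-hydroxy-3,4-dimethoxy-6-(methoxymethoxy)phenyl]-3-(3,4,5-trimethoxyphenyl)prop-2-en-1-one F7.
  - Intramolecular oxa-Michael addition (NaOAc, EtOH, reflux) should give 7,8-dimethoxy-5-(methoxymethoxy)-2-(3,4,5-trimethoxyphenyl)chroman-4-one F8.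
  - Dehydrogenation with DDQ (dioxane, reflux) leads to 12.
  - The C5 acetal is untouched by these basic and neutral conditions, so only the new phenol can close the ring.

**Step 8.**
- Risk: over-oxidation of the two electron-rich arenes by the dioxirane while the enone-type double bond reacts slowly, or ring opening and reclosure of the 5-hydroxy-8-methoxychromone if the acid stage is pushed.
- Fallback (from 12, back at 14 and then 15): the C3 oxygen is introduced through a carbanion and not through an epoxide.
  - C3 lithiation with LiN(i-Pr)2 (THF, −78 °C) and trapping with B(OMe)3 should give dimethyl [7,8-dimethoxy-5-(methoxymethoxy)-4-oxo-2-(3,4,5-trimethoxyphenyl)-4H-chromen-3-yl]boronate F9.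
  - Oxidation with H2O2/AcOH should give 14, which is isolated in this variant.
  - The acetal is then removed under the mildest conditions that work (dilute HCl in MeOH at rt, or MgBr2 with a thiol) to give 15.

**Step 6.**
- Risk: O-acylation of the hindered enolate or a second acylation of the product.
- Fallback (from 9, back at 11): the C2–C3 bond is made by an aldol addition and the oxidation level is adjusted afterwards.
  - The lithium enolate of 9 (LiN(SiMe3)2, THF, −78 °C) is added to 3,4,5-trimethoxybenzaldehyde to give 1-[2-bromo-3,4-dimethoxy-6-(methoxymethoxy)phenyl]-3-hydroxy-3-(3,4,5-trimethoxyphenyl)propan-1-one F10.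
  - Oxidation of the secondary alcohol with DMP (CH2Cl2, rt) gives 11.

## Further compounds

F1 | step 4 | 1-(2-hydroxy-4,5-dimethoxyphenyl)ethanone | CC(=O)c1cc(OC)c(OC)cc1O
F2 | step 4 | 2-acetyl-4,4,5-trimethoxycyclohexa-2,5-dien-1-one | CC(=O)C1=CC(OC)(OC)C(OC)=CC1=O
F3 | step 2 | methyl 4-methoxy-3-(trimethylsilyloxy)but-2-enoate (mixture of geometric isomers) | COCC(O[Si](C)(C)C)=CC(=O)OC
F4 | step 2 | 1,4-dimethoxy-1,3-bis(trimethylsilyloxy)buta-1,3-diene (geometry not defined) | COC=C(O[Si](C)(C)C)C=C(OC)O[Si](C)(C)C
F5 | step 2 | 1-(2-bromo-4,6-dihydroxy-3-methoxyphenyl)ethanone | CC(=O)c1c(O)cc(O)c(OC)c1Br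
F6 | step 7 | 1-[2-hydroxy-3,4-dimethoxy-6-(methoxymethoxy)phenyl]ethanone | CC(=O)c1c(OCOC)cc(OC)c(OC)c1O
F7 | step 7 | (E)-1-[2-hydroxy-3,4-dimethoxy-6-(methoxymethoxy)phenyl]-3-(3,4,5-trimethoxyphenyl)prop-2-en-1-one | COCOc1cc(OC)c(OC)c(O)c1C(=O)/C=C/c1cc(OC)c(OC)c(OC)c1
F8 | step 7 | 7,8-dimethoxy-5-(methoxymethoxy)-2-(3,4,5-trimethoxyphenyl)chroman-4-one (racemic, one enantiomer drawn) | COCOc1cc(OC)c(OC)c2O[C@H](c3cc(OC)c(OC)c(OC)c3)CC(=O)c12
F9 | step 8 | dimethyl [7,8-dimethoxy-5-(methoxymethoxy)-4-oxo-2-(3,4,5-trimethoxyphenyl)-4H-chromen-3-yl]boronate | COCOc1cc(OC)c(OC)c2oc(-c3cc(OC)c(OC)c(OC)c3)c(B(OC)OC)c(=O)c12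
F10 | step 6 | 1-[2-bromo-3,4-dimethoxy-6-(methoxymethoxy)phenyl]-3-hydroxy-3-(3,4,5-trimethoxyphenyl)propan-1-one (racemic, one enantiomer drawn) | COCOc1cc(OC)c(OC)c(Br)c1C(=O)C[C@H](O)c1cc(OC)c(OC)c(OC)c1
A1 | alternative 1 | 3-(benzyloxy)-5,7,8-trimethoxy-2-(3,4,5-trimethoxyphenyl)-4H-chromen-4-one | COc1cc(-c2oc3c(OC)c(OC)cc(OC)c3c(=O)c2OCc2ccccc2)cc(OC)c1OC
A2 | alternative 1 | 3,4,6-trimethoxy-2-[(3,4,5-trimethoxybenzoyl)oxy]benzoyl chloride | COc1cc(OC)c(C(Cl)=O)c(OC(=O)c2cc(OC)c(OC)c(OC)c2)c1OC
A3 | alternative 1 | [(benzyloxy)methylidene]triphenylphosphorane | C(OCc1ccccc1)=P(c1ccccc1)(c1ccccc1)c1ccccc1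
A4 | alternative 2 | 5,7,8-trimethoxy-2-(3,4,5-trimethoxyphenyl)-2H-chromene (racemic, one enantiomer drawn) | COc1cc(OC)c2C=C[C@@H](c3cc(OC)c(OC)c(OC)c3)Oc2c1OC
A5 | alternative 2 | 2,3,5-trimethoxyphenol | COc1cc(O)c(OC)c(OC)c1
A6 | alternative 2 | (E)-3-(3,4,5-trimethoxyphenyl)prop-2-enal | COc1cc(/C=C/C=O)cc(OC)c1OC
A7 | alternative 3 | 4,5-dimethoxy-2-(2-methyl-1,3-dioxolan-2-yl)-3-(triisopropylsilyloxy)phenol | CC1(OCCO1)c1c(O)cc(OC)c(OC)c1O[Si](C(C)C)(C(C)C)C(C)C
A8 | alternative 3 | 2,3-dimethoxycyclobut-2-en-1-one | COC1=C(OC)C(=O)C1
A9 | alternative 3 | triisopropyl{[(2-methyl-1,3-dioxolan-2-yl)ethynyl]oxy}silane | CC1(OCCO1)C#CO[Si](C(C)C)(C(C)C)C(C)C
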